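Assumption: side-chain atoms are numbered C1' (OCH2) to C8' (terminal CH2), the benzene ring of the coumarin is ring A and the pyranone is ring B; (R)-glycidol, 7-hydroxy-8-methoxycoumarin and 2-bromopropene are taken as purchasable.

## Analysis of the target

The target is a 7-alkoxy-8-methoxycoumarin: benzene ring A fused to α-pyranone ring B, a methyl ether on C8 and an oxidised ten-carbon chain on O7. The chain holds an E-trisubstituted alkene C2'=C3', a methylene C4', two adjacent secondary carbinols C5' (S) and C6' (R), and an isopropenyl end C7'=C8'. With C4'–C5'–C6'–C7' drawn as a zigzag the two hydroxyls lie on opposite faces (anti), and no ring in the chain holds this relationship; the alkene geometry is a third stereo-element. The sensitive groups are the lactone of ring B with its conjugated C3=C4 bond (hydroxide, hydride, hard carbanions), the allylic aryl ether C1'–O7 (acid, low-valent metals, heat) and the allylic C6' carbinol. The difficulty is the control of two neighbouring acyclic stereocentres in the presence of a lactone that tolerates few organometallic reagents. The route rests on one feature: C6' is a carbinol between the sp2 carbon C7' and the oxygen-bearing C5'. The C6'–C7' bond can therefore be made by adding an isopropenyl metal to a C6' aldehyde, with the C5' oxygen directing the approach.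

## Retrosynthetic reasoning

Target 13 is taken back to its C5' mono-silyl ether 12. Only an O–Si bond is cut. The silyl group is the control element of the preceding step, and its removal needs no base strong enough to open ring B.

In 12 the C6'–C7' bond is cut, which gives aldehyde 9 and 2-bromopropene 10, used as its chromium reagent 11. This is the one C–C bond of the diol unit whose formation creates a stereocentre directly next to an existing one while bringing in a complete three-carbon unit. Cutting C5'–C6' would require two centres to be controlled at once, and cutting C3'–C4' would leave both to be made on a separate fragment. The gain is that the whole coumarin–chain assembly is finished before the stereochemical step, and 9 carries a single stereocentre. The forward reaction must add to the aldehyde only, anti to the C5' oxygen, and must not enolise C5'.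

Aldehyde 9 is traced to primary alcohol 8 and this to bis-silyl ether 7. No skeletal bond is cut. Using one silyl group on both oxygens saves a differentiating step early on. The forward steps must tell the primary from the secondary silyl ether and oxidise without epimerisation.

In 7 the C1'–O7 bond is cut, giving allylic alcohol 5 and phenol 6. This is the natural polar bond, and it keeps the lactone out of the organoaluminium chemistry that builds the alkene. The forward reaction must O-alkylate without allylic transposition and keep the E geometry.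

In 5 the C3'–CH3 and C1'–C2' bonds are cut, leading to terminal alkyne 3 through alkenylalane 4. A syn carbometalation fixes the E geometry by mechanism, whereas an olefination of a methyl ketone would give mixtures. The forward step must deliver the methyl group to the internal alkyne carbon and then form the C1'–C2' bond with retention.

Alkyne 3 comes from diol 2 by cutting the O–Si bonds, and 2 from epoxide 1 by cutting C3'–C4'. The C5' stereocentre is bought with 1 and is never a reaction site. The descriptor changes from R in 1 to S in 2 only because substituent priorities change.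

## Alternatives that were turned down

Alternative 1: The C5'–C6' bond is cut so that both carbinols arise together. In the forward step a chiral ortho-cyclometallated iridium–bisphosphine catalyst dehydrogenates the primary alcohol 7-{[(2E)-5-hydroxy-3-methylpent-2-en-1-yl]oxy}-8-methoxy-2H-chromen-2-one A2. It couples the transient aldehyde with 2-methylprop-2-ene-1,1-diyl dibenzoate A3 to give the anti monobenzoate (3R,4S,6E)-4-hydroxy-8-[(8-methoxy-2-oxo-2H-chromen-7-yl)oxy]-2,6-dimethylocta-1,6-dien-3-yl benzoate A1.
- For: no chiral starting material, no aldehyde to isolate, the C–C bond and both stereocentres in one catalytic step, and about six steps in all.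
- Against: A3 carries a methyl group on the central allyl carbon. An oxygen-substituted allyl iridium with that pattern is not an established donor, and the methyl sits where the closed transition state is tight, so rate, anti selectivity and enantioselectivity are all open. The catalyst that ionises A3 can also ionise the allylic aryl ether of A2. The hot carbonate medium and the later ester methanolysis both act next to the lactone.
- Comparison: it is stronger on step count and on using catalytic chirality. The chosen route offers instead a purchased C5' centre and a single relative configuration to induce, by a reaction class with direct precedent on α-silyloxy aldehydes.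

Alternative 2: C1'–C2' and C3'–CH3 are cut on the alkyne (4S,5R)-2,2-dimethyl-4-(prop-2-yn-1-yl)-5-(prop-1-en-2-yl)-1,3-dioxolane A5, whose two stereocentres come from 2-deoxy-D-ribose A7. In the forward step zirconium-catalysed methylalumination of A5 is followed by capture of the alkenylalane with 7-(chloromethoxy)-8-methoxy-2H-chromen-2-one A6. This gives 7-{[(2E)-4-[(4S,5R)-2,2-dimethyl-5-(prop-1-en-2-yl)-1,3-dioxolan-4-yl]-3-methylbut-2-en-1-yl]oxy}-8-methoxy-2H-chromen-2-one A4.
- For: the anti diol is bought, so no stereoselective step is needed; on this point it is stronger than the chosen route. One operation makes the E alkene and attaches the ring system.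
- Against: turning the hydroxymethyl end of A7 into the isopropenyl group takes an oxidation, methyl addition, oxidation and methylenation sequence. That sequence passes through a carbonyl group alpha to a cis-dioxolane, which epimerises readily and would erode the purchased relationship. The organoaluminium medium can open the acetonide and attack the lactone of A6. A6 is a labile alkylating agent that must be made, and alkenylalane capture is established only for simple alkoxymethyl chlorides. The route would need ten steps or more.
- Comparison: the chosen route uses the same carbometalation on a robust bis-silyl ether with a one-carbon electrophile, and accepts one diastereoselective step in return.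

Alternative 3: C3'–C4' is cut between the alkenyl iodide 7-{[(2E)-3-iodobut-2-en-1-yl]oxy}-8-methoxy-2H-chromen-2-one A9 and the epoxide tert-butyldimethyl{[(1R)-2-methyl-1-[(2S)-oxiran-2-yl]prop-2-en-1-yl]oxy}silane A10. In the forward step a nitrogen-ligated nickel catalyst, an iodide co-catalyst and a metal powder reductant join the two electrophiles at the terminal epoxide carbon. The product is 7-{[(2E,5S,6R)-6-[(tert-butyldimethylsilyl)oxy]-5-hydroxy-3,7-dimethylocta-2,7-dien-1-yl]oxy}-8-methoxy-2H-chromen-2-one A8.
- For: it is the most convergent plan. Both stereocentres are finished and purified on a small fragment, and the E geometry is carried in by A9.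
- Against: low-valent nickel is kept in the flask at a much higher loading than in the chosen key step, with a stoichiometric reductant regenerating it. Insertion into the allylic aryl ether of A9, with loss of the coumarin-7-olate, is therefore a serious competitor. A10 requires an asymmetric epoxidation of the vinyl group of a dienol in the presence of the more electron-rich isopropenyl group, against the usual rate order. A9 needs its own geometry-defined synthesis.
- Comparison: it is stronger on convergence. The chosen route has one uncertain step where this plan has two or three.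

Key step: step 7

## Route

Step 1
Reactants: 1 (R)-glycidol, [(2R)-oxiran-2-yl]methanol
Product: 2 (2S)-pent-4-yne-1,2-diol
Conditions: LiC≡CH·H2NCH2CH2NH2 (3 equiv), DMSO, 0 °C to rt; aq. NH4Cl
Reagents that add atoms: lithium acetylide–ethylenediamine complex, [Li+].[C-]#C.NCCN
Why: Acetylide opens the epoxide at its unsubstituted carbon (SN2 epoxide opening, known for glycidol and its ethers) and forms the C3'–C4' bond; the carbinol carbon is not a reaction site and the degenerate Payne rearrangement of the alkoxide returns the same enantiomer, so the future C5' keeps its configuration (R becomes S only through a priority change).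

Step 2
Reactants: 2 (2S)-pent-4-yne-1,2-diol
Product: 3 (4S)-4,5-bis[(tert-butyldimethylsilyl)oxy]pent-1-yne
Conditions: TBSCl (2.5 equiv), imidazole, DMAP (cat.), DMF, rt
Reagents that add atoms: tert-butyldimethylsilyl chloride, CC(C)(C)[Si](C)(C)Cl
Why: Imidazole-promoted silylation of both hydroxyls; the silyl ethers are inert to organoaluminium reagents, and the secondary one later serves as the control element of step 7.

Step 3
Reactants: 3 (4S)-4,5-bis[(tert-butyldimethylsilyl)oxy]pent-1-yne
Product: 5 (2E,5S)-5,6-bis[(tert-butyldimethylsilyl)oxy]-3-methylhex-2-en-1-ol, via alkenyldimethylalane 4 (not isolated)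
Conditions: Me3Al (3 equiv), Cp2ZrCl2 (0.3 equiv), CH2Cl2, 0 °C to rt; then (CH2O)n, 0 °C to rt; aq. KNaC4H4O6
Reagents that add atoms: trimethylaluminium, C[Al](C)C; paraformaldehyde (as formaldehyde), C=O
Why: Negishi zirconium-catalysed carboalumination adds methyl and aluminium syn across the terminal alkyne with methyl on the internal carbon, and alkenylalane 4 adds to formaldehyde with retention, so the C2'=C3' alkene is formed E; the C5' centre is remote and unaffected.

Step 4
Reactants: 5 (2E,5S)-5,6-bis[(tert-butyldimethylsilyl)oxy]-3-methylhex-2-en-1-ol; 6 7-hydroxy-8-methoxy-2H-chromen-2-one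
Product: 7 7-{[(2E,5S)-5,6-bis[(tert-butyldimethylsilyl)oxy]-3-methylhex-2-en-1-yl]oxy}-8-methoxy-2H-chromen-2-one
Conditions: PPh3, DIAD, THF, 0 °C to rt
Reagents that add atoms: none
Why: Mitsunobu etherification: the phenol of 6, acidified by the conjugated lactone carbonyl, displaces the primary allylic oxyphosphonium at C1' by SN2 under neutral conditions, so the E alkene and ring B stay intact.

Step 5
Reactants: 7 7-{[(2E,5S)-5,6-bis[(tert-butyldimethylsilyl)oxy]-3-methylhex-2-en-1-yl]oxy}-8-methoxy-2H-chromen-2-one
Product: 8 7-{[(2E,5S)-5-[(tert-butyldimethylsilyl)oxy]-6-hydroxy-3-methylhex-2-en-1-yl]oxy}-8-methoxy-2H-chromen-2-one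
Conditions: HF·pyridine, pyridine, THF, 0 °C
Reagents that add atoms: none
Why: Buffered HF cleaves the unhindered primary silyl ether faster than the secondary one (selective desilylation on steric grounds); the acidic fluoride source causes no silyl migration and does not open ring B.

Step 6
Reactants: 8 7-{[(2E,5S)-5-[(tert-butyldimethylsilyl)oxy]-6-hydroxy-3-methylhex-2-en-1-yl]oxy}-8-methoxy-2H-chromen-2-one
Product: 9 (2S,4E)-2-[(tert-butyldimethylsilyl)oxy]-6-[(8-methoxy-2-oxo-2H-chromen-7-yl)oxy]-4-methylhex-4-enal
Conditions: Dess–Martin periodinane, NaHCO3, CH2Cl2, 0 °C to rt; used crude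
Reagents that add atoms: none
Why: Dess–Martin oxidation is mild and non-basic, so the α-silyloxy aldehyde should form without epimerisation at C5' and without touching the alkene or the aryl ether; the aldehyde is taken on directly.

Step 7
Reactants: 9 (2S,4E)-2-[(tert-butyldimethylsilyl)oxy]-6-[(8-methoxy-2-oxo-2H-chromen-7-yl)oxy]-4-methylhex-4-enal; 10 2-bromopropene
Product: 12 7-{[(2E,5S,6R)-5-[(tert-butyldimethylsilyl)oxy]-6-hydroxy-3,7-dimethylocta-2,7-dien-1-yl]oxy}-8-methoxy-2H-chromen-2-one, via isopropenylchromium dichloride 11 (not isolated)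
Conditions: CrCl2 (6 equiv), NiCl2 (2 mol%), 10 (3 equiv), degassed DMF, rt
Reagents that add atoms: none
Why: CrCl2 reduces NiCl2 to zerovalent nickel, which inserts into the C–Br bond of 10 and passes the isopropenyl group to trivalent chromium; the alkenylchromium 11 then adds to the aldehyde carbon of 9 and forms the C6'–C7' bond (Nozaki–Hiyama–Kishi reaction, known for α-silyloxy aldehydes). No ring closes. The new stereocentre C6' is set by C5' through the polar Felkin–Anh arrangement: the bulky silyl ether does not chelate chromium, the C5'–O bond lies anti to the incoming carbon, and the nucleophile passes the C5' hydrogen and not C4', which should give the 5',6'-anti product, that is (6'R) beside (5'S). The step needs facial selectivity at C6' and chemoselectivity for the aldehyde; the first comes from the C5' silyloxy group, the second from the low basicity and carbonyl selectivity of alkenylchromium reagents, which leave the lactone of ring B, its C3=C4 bond and the C5' centre untouched. Insertion of zerovalent nickel into the allylic C1'–O7 bond is the competing path and is held back by the low NiCl2 loading and the excess of 10.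

Step 8
Reactants: 12 7-{[(2E,5S,6R)-5-[(tert-butyldimethylsilyl)oxy]-6-hydroxy-3,7-dimethylocta-2,7-dien-1-yl]oxy}-8-methoxy-2H-chromen-2-one
Product: 13 7-{[(2E,5S,6R)-5,6-dihydroxy-3,7-dimethylocta-2,7-dien-1-yl]oxy}-8-methoxy-2H-chromen-2-one
Conditions: TBAF, AcOH, THF, 0 °C to rt
Reagents that add atoms: none
Why: Fluoride cleaves the Si–O bond (silyl ether deprotection); buffering with acetic acid keeps the medium from opening the lactone, and neither carbinol centre is a reaction site.

## Compound list

1 | (R)-glycidol, [(2R)-oxiran-2-yl]methanol | OC[C@@H]1CO1 | starting material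
2 | (2S)-pent-4-yne-1,2-diol | OC[C@@H](O)CC#C | intermediate
3 | (4S)-4,5-bis[(tert-butyldimethylsilyl)oxy]pent-1-yne | CC(C)(C)[Si](C)(C)OC[C@@H](O[Si](C)(C)C(C)(C)C)CC#C | intermediate
4 | [(1E,4S)-4,5-bis[(tert-butyldimethylsilyl)oxy]-2-methylpent-1-en-1-yl]dimethylalane (formed in the flask) | CC(C)(C)[Si](C)(C)OC[C@@H](O[Si](C)(C)C(C)(C)C)C/C(C)=C/[Al](C)C | intermediate
5 | (2E,5S)-5,6-bis[(tert-butyldimethylsilyl)oxy]-3-methylhex-2-en-1-ol | CC(C)(C)[Si](C)(C)OC[C@@H](O[Si](C)(C)C(C)(C)C)C/C(C)=C/CO | intermediate
6 | 7-hydroxy-8-methoxy-2H-chromen-2-one | Oc1ccc2ccc(=O)oc2c1OC | starting material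
7 | 7-{[(2E,5S)-5,6-bis[(tert-butyldimethylsilyl)oxy]-3-methylhex-2-en-1-yl]oxy}-8-methoxy-2H-chromen-2-one | CC(C)(C)[Si](C)(C)OC[C@@H](O[Si](C)(C)C(C)(C)C)C/C(C)=C/COc1ccc2ccc(=O)oc2c1OC | intermediate
8 | 7-{[(2E,5S)-5-[(tert-butyldimethylsilyl)oxy]-6-hydroxy-3-methylhex-2-en-1-yl]oxy}-8-methoxy-2H-chromen-2-one | OC[C@@H](O[Si](C)(C)C(C)(C)C)C/C(C)=C/COc1ccc2ccc(=O)oc2c1OC | intermediate
9 | (2S,4E)-2-[(tert-butyldimethylsilyl)oxy]-6-[(8-methoxy-2-oxo-2H-chromen-7-yl)oxy]-4-methylhex-4-enal | O=C[C@@H](O[Si](C)(C)C(C)(C)C)C/C(C)=C/COc1ccc2ccc(=O)oc2c1OC | intermediate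
10 | 2-bromopropene | C=C(C)Br | starting material
11 | dichloro(prop-1-en-2-yl)chromium, isopropenylchromium dichloride with trivalent chromium (formed in the flask) | C=C(C)[Cr](Cl)Cl | intermediate
12 | 7-{[(2E,5S,6R)-5-[(tert-butyldimethylsilyl)oxy]-6-hydroxy-3,7-dimethylocta-2,7-dien-1-yl]oxy}-8-methoxy-2H-chromen-2-one | C=C(C)[C@@H](O)[C@@H](O[Si](C)(C)C(C)(C)C)C/C(C)=C/COc1ccc2ccc(=O)oc2c1OC | intermediate
13 | 7-{[(2E,5S,6R)-5,6-dihydroxy-3,7-dimethylocta-2,7-dien-1-yl]oxy}-8-methoxy-2H-chromen-2-one | C=C(C)[C@@H](O)[C@@H](O)C/C(C)=C/COc1ccc2ccc(=O)oc2c1OC | target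

## Step count and least certain steps

Total step count: 8. Longest linear sequence: 8 steps, from 1 to 13; 6 and 10 are purchased and enter at steps 4 and 7.

Step 7 (key step). Two things are most likely to go wrong. The first is poor facial selectivity, because the only substituent on C5' other than the silyloxy group is a methylene and the Felkin preference of an alkenylchromium may be modest. The second is competing insertion of zerovalent nickel into the allylic C1'–O7 bond. Within the step, a chiral sulfonamide ligand on chromium matched to the substrate preference can reinforce the selectivity.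

The fallback sets C6' by chelation-controlled reduction instead of by addition. It sets out from 12, obtained as a mixture with the (5S,6S)-epimeric alcohol F1, and returns at 13. The mixture is oxidised with Dess–Martin periodinane to the single α-silyloxy enone F2. The silyl ether is cleaved with HF·pyridine to the α-hydroxy enone F3. F3 is reduced with Zn(BH4)2 in Et2O at −20 °C. Zinc bridges the ketone oxygen and the C5' hydroxyl, and hydride enters from the face of the chelate opposite C4', which should give the anti diol 13 directly.

Step 3. Capture of alkenylalane 4 by polymeric formaldehyde may be incomplete, and protonolysis on work-up would then give the des-hydroxymethyl alkene. The fallback changes the C1'–C2' bond-forming species from an alane to an alkenyllithium. It sets out from 3 and returns at 5. The carboalumination mixture is quenched with I2 to give the alkenyl iodide (1E,4S)-4,5-bis[(tert-butyldimethylsilyl)oxy]-1-iodo-2-methylpent-1-ene F4. Iodine–lithium exchange with t-BuLi in Et2O at −78 °C and addition of the alkenyllithium to monomeric formaldehyde then give 5 with the geometry retained.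

Step 1. Base-induced oligomerisation of glycidol and loss of the small water-soluble diol on work-up may cut the throughput. The fallback builds the alkyne by homologation instead of epoxide opening. It replaces 1 by the purchased acetonide 2-[(4S)-2,2-dimethyl-1,3-dioxolan-4-yl]ethan-1-ol F5 and returns at 2. Swern oxidation gives 2-[(4S)-2,2-dimethyl-1,3-dioxolan-4-yl]acetaldehyde F6. Seyferth–Gilbert homologation with the Ohira–Bestmann reagent (K2CO3, MeOH) gives (4S)-2,2-dimethyl-4-(prop-2-yn-1-yl)-1,3-dioxolane F7. Aqueous acetic acid then releases 2.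

Step 5. Over-cleavage to the diol or stalled conversion may make the mono-desilylation inefficient. The fallback removes the need for a selective deprotection. It sets out from 7 and returns at 13.
- Both silyl groups are removed with TBAF and AcOH to give the diol 7-{[(2E,5S)-5,6-dihydroxy-3-methylhex-2-en-1-yl]oxy}-8-methoxy-2H-chromen-2-one F8.
- TESCl and imidazole give the bis(triethylsilyl) ether F9.
- Swern oxidation converts the primary triethylsilyl ether directly into the aldehyde and leaves the secondary one, giving the α-triethylsilyloxy aldehyde F10.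
- The chromium-mediated addition of 10 under the conditions of step 7 gives the triethylsilyl analogue of 12, F11.
- Buffered fluoride then gives 13.

## Further compounds

F1 | step 7 | 7-{[(2E,5S,6S)-5-[(tert-butyldimethylsilyl)oxy]-6-hydroxy-3,7-dimethylocta-2,7-dien-1-yl]oxy}-8-methoxy-2H-chromen-2-one | C=C(C)[C@H](O)[C@@H](O[Si](C)(C)C(C)(C)C)C/C(C)=C/COc1ccc2ccc(=O)oc2c1OC
F2 | step 7 | 7-{[(2E,5S)-5-[(tert-butyldimethylsilyl)oxy]-3,7-dimethyl-6-oxoocta-2,7-dien-1-yl]oxy}-8-methoxy-2H-chromen-2-one | C=C(C)C(=O)[C@@H](O[Si](C)(C)C(C)(C)C)C/C(C)=C/COc1ccc2ccc(=O)oc2c1OC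
F3 | step 7 | 7-{[(2E,5S)-5-hydroxy-3,7-dimethyl-6-oxoocta-2,7-dien-1-yl]oxy}-8-methoxy-2H-chromen-2-one | C=C(C)C(=O)[C@@H](O)C/C(C)=C/COc1ccc2ccc(=O)oc2c1OC
F4 | step 3 | (1E,4S)-4,5-bis[(tert-butyldimethylsilyl)oxy]-1-iodo-2-methylpent-1-ene | CC(C)(C)[Si](C)(C)OC[C@@H](O[Si](C)(C)C(C)(C)C)C/C(C)=C/I
F5 | step 1 | 2-[(4S)-2,2-dimethyl-1,3-dioxolan-4-yl]ethan-1-ol | OCC[C@H]1COC(C)(C)O1
F6 | step 1 | 2-[(4S)-2,2-dimethyl-1,3-dioxolan-4-yl]acetaldehyde | O=CC[C@H]1COC(C)(C)O1
F7 | step 1 | (4S)-2,2-dimethyl-4-(prop-2-yn-1-yl)-1,3-dioxolane | C#CC[C@H]1COC(C)(C)O1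
F8 | step 5 | 7-{[(2E,5S)-5,6-dihydroxy-3-methylhex-2-en-1-yl]oxy}-8-methoxy-2H-chromen-2-one | OC[C@@H](O)C/C(C)=C/COc1ccc2ccc(=O)oc2c1OC
F9 | step 5 | 8-methoxy-7-{[(2E,5S)-3-methyl-5,6-bis[(triethylsilyl)oxy]hex-2-en-1-yl]oxy}-2H-chromen-2-one | CC[Si](CC)(CC)OC[C@@H](O[Si](CC)(CC)CC)C/C(C)=C/COc1ccc2ccc(=O)oc2c1OC
F10 | step 5 | (2S,4E)-6-[(8-methoxy-2-oxo-2H-chromen-7-yl)oxy]-4-methyl-2-[(triethylsilyl)oxy]hex-4-enal | O=C[C@@H](O[Si](CC)(CC)CC)C/C(C)=C/COc1ccc2ccc(=O)oc2c1OC
F11 | step 5 | 7-{[(2E,5S,6R)-6-hydroxy-3,7-dimethyl-5-[(triethylsilyl)oxy]octa-2,7-dien-1-yl]oxy}-8-methoxy-2H-chromen-2-one | C=C(C)[C@@H](O)[C@@H](O[Si](CC)(CC)CC)C/C(C)=C/COc1ccc2ccc(=O)oc2c1OC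
A1 | alternative 1 | (3R,4S,6E)-4-hydroxy-8-[(8-methoxy-2-oxo-2H-chromen-7-yl)oxy]-2,6-dimethylocta-1,6-dien-3-yl benzoate | C=C(C)[C@@H](OC(=O)c1ccccc1)[C@@H](O)C/C(C)=C/COc1ccc2ccc(=O)oc2c1OC
A2 | alternative 1 | 7-{[(2E)-5-hydroxy-3-methylpent-2-en-1-yl]oxy}-8-methoxy-2H-chromen-2-one | OCC/C(C)=C/COc1ccc2ccc(=O)oc2c1OC
A3 | alternative 1 | 2-methylprop-2-ene-1,1-diyl dibenzoate | C=C(C)C(OC(=O)c1ccccc1)OC(=O)c1ccccc1
A4 | alternative 2 | 7-{[(2E)-4-[(4S,5R)-2,2-dimethyl-5-(prop-1-en-2-yl)-1,3-dioxolan-4-yl]-3-methylbut-2-en-1-yl]oxy}-8-methoxy-2H-chromen-2-one | C=C(C)[C@H]1OC(C)(C)O[C@H]1C/C(C)=C/COc1ccc2ccc(=O)oc2c1OC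
A5 | alternative 2 | (4S,5R)-2,2-dimethyl-4-(prop-2-yn-1-yl)-5-(prop-1-en-2-yl)-1,3-dioxolane | C=C(C)[C@H]1OC(C)(C)O[C@H]1CC#C
A6 | alternative 2 | 7-(chloromethoxy)-8-methoxy-2H-chromen-2-one | ClCOc1ccc2ccc(=O)oc2c1OC
A7 | alternative 2 | 2-deoxy-D-ribose, (3S,4R)-3,4,5-trihydroxypentanal | O=CC[C@H](O)[C@H](O)CO
A8 | alternative 3 | 7-{[(2E,5S,6R)-6-[(tert-butyldimethylsilyl)oxy]-5-hydroxy-3,7-dimethylocta-2,7-dien-1-yl]oxy}-8-methoxy-2H-chromen-2-one | C=C(C)[C@@H](O[Si](C)(C)C(C)(C)C)[C@@H](O)C/C(C)=C/COc1ccc2ccc(=O)oc2c1OC
A9 | alternative 3 | 7-{[(2E)-3-iodobut-2-en-1-yl]oxy}-8-methoxy-2H-chromen-2-one | C/C(I)=C\COc1ccc2ccc(=O)oc2c1OC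
A10 | alternative 3 | tert-butyldimethyl{[(1R)-2-methyl-1-[(2S)-oxiran-2-yl]prop-2-en-1-yl]oxy}silane | C=C(C)[C@@H](O[Si](C)(C)C(C)(C)C)[C@@H]1CO1
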